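## Structural features

The target (C30H22O17) is a linear chain of five benzene rings, lettered A to E from the 2,4,6-trihydroxyphenyl end, joined only by four diaryl ether oxygens; it carries thirteen free phenolic hydroxyls and has no carbon–carbon bond between rings. Ring A is bound through C4 (hydroxyls at C1, C3, C5); ring B carries the ring A oxygen at C1, the ring C oxygen at the adjacent C6 and hydroxyls at C3 and C5; ring C is bridged 1,4 (C1 to ring B, C4 to ring D) with hydroxyls at C3 and C5; ring D carries the ring C oxygen at C1, a lone CH at C2, hydroxyls at C3, C4 and C5 and the ring E oxygen at C6; ring E is a 3,4,5-trihydroxyphenyl group bound through C1. There is no stereocentre and no axis that has to be controlled, so no stereocentres stand next to each other and the problem is one of oxygenation pattern and C–O bond formation only. The fragile groups are the hydroxyls themselves: the pyrogallol-type arrays of rings D and E and the 1,4-dioxygenated rings C and D oxidise easily in air, most of all as phenoxides, so every hydroxyl has to stay masked until the last step. The real difficulty is twofold: each ether oxygen sits on one carbon flanked by two oxygenated carbons (ring A C4, ring B C6, ring C C4, ring D C6), so every ether joins a di-ortho-substituted, electron-rich partner, and ring D needs oxygen on five contiguous carbons with two different fates. The key step exploits ring D: its C3–C4–C5–C6 stretch is the carbon skeleton of a squaric ester and the C1(O–ring C)–C2(H) pair is a 1-aryloxyvinyl unit, so ring D can be grown around a ring C–O bond that already exists and the hindered ether at ring C C4 never has to be made by coupling.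

## Logic of the disconnections

29 to 28: the thirteen O–CH3 bonds are cut. The free polyphenol is too easily oxidised to be carried through any coupling, and methyl is the group that 1, 5, 13, 23 and 24 already bring. The gain is that all earlier chemistry runs on robust aryl methyl ethers; the demand is an exhaustive Lewis-acid demethylation that leaves the four diaryl ethers alone.

28 to 22 and 27: the ring C C1–O bond of the B–O–C ether is cut. The oxygen stays on the hindered ring B carbon as a phenol, and the carbon electrophile is ring C C1, the only ether carbon with two ortho hydrogens on a ring that is not an end group. This splits five rings into three plus two. The forward palladium-catalysed C–O coupling must outrun attack of the phenoxide on the sulfur of the triflate.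

27 to 25, then to 23 and 24: the phenolic C–O bond of ring B is traced back to a formyl carbon (aryl migration on oxidation), and the A–O–B ether to substitution of fluoride ortho to that formyl group. The formyl group thus serves twice, as activator and as latent hydroxyl, and the unit comes from two purchased arenes in two steps. The demand is a substitution by a di-ortho-substituted phenoxide on a donor-substituted ring.

22 to 21 to 20: the S–O bond and then the O–isopropyl bond on ring C are cut. One oxygen among nine alkyl ethers must be unmasked, so it is carried as a secondary alkyl ether that a boron Lewis acid ionises at low temperature while methyl ethers survive. The demand is that rate difference.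

20 to 12 and 17, then 17 to 14 to 13: the ring E C1–O bond of the D–O–E ether is cut. The oxygen stays on the hindered ring D C6 and ring E enters as an aryne, which is insensitive to crowding at the nucleophile. The methoxy group next to the triple bond steers the phenoxide to the remote aryne carbon. The silyl ether of 12 is both the protecting group and the latent phenoxide, released by the same fluoride that generates the aryne. 17 comes from 13 by C–Br, C–Si and S–O bond formation.

12 to 11: the O–CH3 bond at ring D C3 is cut; in 11 this is the only free hydroxyl, so no selectivity is asked of the methylation.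

11 to 8 (key disconnection): the C2–C3 bond of ring D is cut (retro six-electron closure) and the C3–C6 bond re-formed (retro four-electron opening), which contracts ring D to a cyclobutenone. Five ring D oxygens reduce to a squaric ester plus an enol ether, the C–O–D ether is already in place, and the C3 and C6 oxygens emerge differentiated (free hydroxyl and silyl ether). The carbinol oxygen is capped with silicon for that reason and to avoid an air-sensitive free hydroquinone. The demand is outward rotation of the silyloxy group and survival of the acid-labile enol ether.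

8 to 4 and 5: the C–C bond between the carbinol carbon and the vinylic α-carbon, and the O–Si bond, are cut. This calls for selective α-metalation of 4 by an alkyllithium. A benzyl ether on ring C would lose a benzylic proton to that base and undergo a 1,2-Wittig shift, so the ring C para oxygen is carried as an isopropyl ether, which has no such proton and is a poorer ortho director.

4 to 3 to 2 to 1: the vinyl C–O bond, the O–isopropyl bond and the two O–H bonds of the hydroquinone are cut. Ring C then comes with all four oxygens from a purchased quinone; the demand is mono-alkylation at the unhindered, more acidic hydroxyl of 2.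

## Other disconnections considered

Alternative 1: The cut removes the hydroxyl oxygens at ring A C1 and ring B C3 and leads back to the dideoxy pentamer A1 (1,3-dimethoxy-5-[2-(2,6-dimethoxyphenoxy)-6-methoxyphenoxy]-2-[3,4,5-trimethoxy-2-(3,4,5-trimethoxyphenoxy)phenoxy]benzene). In the forward sense an iridium bipyridine catalyst with a diboron reagent would borylate both C–H bonds, and an oxidant added to the same flask would convert both C–B bonds to C–O bonds, giving diol A2 (the undeca-O-methyl target with free hydroxyls at ring A C1 and ring B C3).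
- In its favour: in A1 these two C–H bonds are the only aromatic ones without an ortho substituent, so sterically governed borylation should find them.
- Against it here: it does nothing for ring D or the four hindered ethers, which A1 needs just as 28 does. The two oxygens it installs can be bought in 23 and 24. Electron-rich arenes borylate slowly, and a twofold reaction that stops halfway leaves a mono-hydroxylated pentamer to separate. A2 goes straight into global demethylation, so its free hydroxyls give no handle.
- Structure: it simplifies the two easy rings, the chosen plan the hard one.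
- Mechanism: both rest on an intrinsically regioselective event; in predictability of regiochemistry the alternative is the equal of the chosen plan. It is better on one point: rings A and B would be less electron-rich while the A–B ether is made.
- Step economy: one step is added at the end and none is saved.

Alternative 2: The cut opens ring A at the C2–C3 and C5–C6 bonds and leads back to aryloxymalonate A3 (diethyl 2-[2-(benzyloxy)-3,5-dimethoxyphenoxy]propanedioate) and ketodiester A4 (diethyl 3-oxopentanedioate). In the forward sense an alkoxide base would bring about two Claisen acylations, each methylene of A4 attacking one ester carbonyl of A3, closing ring A as triol A5 (diethyl 5-[2-(benzyloxy)-3,5-dimethoxyphenoxy]-2,4,6-trihydroxybenzene-1,3-dicarboxylate).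
- In its favour: the A–O–B ether would be made on an sp3 carbon by O-alkylation when A3 is prepared, not by arylating a di-ortho-substituted phenol. On this bond the alternative is better than step 12 of the chosen plan. Ring A would also arrive without methyl ethers.
- Against it here: A3 has an acidic C–H and would sit as an enolate whose esters are poor acyl donors. A4 is prone to self-condensation. The two ester groups of A5 must be hydrolysed and decarboxylated, and the free triol must be re-protected before the B–C coupling.
- Structure: it constructs the one ring that can be bought with all its oxygens.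
- Mechanism: consecutive carbonyl condensations under equilibrium with competing paths, against a unimolecular pericyclic cascade whose regiochemistry is fixed by connectivity.
- Step economy: at least four steps for ring A against two (steps 12 and 13) for the whole A–B unit.

Alternative 3: The cut opens ring C at its C2–C3 bond and leads to the open-chain triketo ester A7 (methyl 3,5-dioxo-2-[3,4,5-trimethoxy-2-(3,4,5-trimethoxyphenoxy)phenoxy]hexanoate) and on to pyranone A6 (4-hydroxy-6-methyl-3-[3,4,5-trimethoxy-2-(3,4,5-trimethoxyphenoxy)phenoxy]-2H-pyran-2-one). In the forward sense methoxide would open the lactone of A6 to A7, whose methyl terminus would attack the ester carbonyl and close ring C as triol A8 (2-[3,4,5-trimethoxy-2-(3,4,5-trimethoxyphenoxy)phenoxy]benzene-1,3,5-triol).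
- In its favour: like the chosen plan it grows an aromatic ring around an aryl–oxygen bond that already exists; in this concept it is the equal of the chosen plan. It is better in that ring C would arrive with its two flanking hydroxyls free, leaving two fewer methyl ethers to cleave.
- Against it here: it presupposes the complete ring D–E unit, so the pentaoxygenated ring must come from elsewhere. The methyl terminus of A7 is its least acidic carbon, while return to A6 by lactonisation is easy. Putting the aryloxy group on C3 of the pyranone is itself a hindered C–O bond formation. Only the para hydroxyl of A8 may be arylated afterwards.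
- Structure: it addresses ring C, which the chosen plan takes from 1 with all four oxygens in place.
- Mechanism: a base-mediated condensation under equilibrium control against a thermal pericyclic cascade.
- Step economy: no saving; ring C costs two steps (1 and 2) in the chosen plan.

Key step: step 5

Assumption: 2,4,6-trimethoxyphenol (23) and 2-fluoro-4,6-dimethoxybenzaldehyde (24) are treated as catalogue compounds.

## Route

Step 1
Reactants: 1 2,6-dimethoxy-1,4-benzoquinone
Product: 2 2,6-dimethoxybenzene-1,4-diol
Conditions: Na2S2O4, EtOAc/H2O, rt, N2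
Reagents that add atoms: none
Why: Dithionite reduction of a quinone to its hydroquinone is fast and clean in a two-phase system; the product should be kept under nitrogen and used at once because it re-oxidises in air.

Step 2
Reactants: 2 2,6-dimethoxybenzene-1,4-diol
Product: 3 2,6-dimethoxy-4-(propan-2-yloxy)phenol
Conditions: 2-bromopropane (1.2 equiv), K2CO3 (1.1 equiv), DMF, 50 °C, Ar
Reagents that add atoms: 2-bromopropane, CC(C)Br
Why: Williamson etherification; the C4 hydroxyl has no ortho substituent and is the more acidic one (two meta methoxy groups), whereas the C1 hydroxyl is flanked by two methoxy groups and is slow toward a secondary halide, so mono-alkylation at C4 is expected.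

Step 3
Reactants: 3 2,6-dimethoxy-4-(propan-2-yloxy)phenol
Product: 4 2-(ethenyloxy)-1,3-dimethoxy-5-(propan-2-yloxy)benzene
Conditions: CaC2 (3 equiv), KOH (0.5 equiv), DMSO, H2O (6 equiv), 110 °C, sealed tube
Reagents that add atoms: calcium carbide, [Ca+2].[C-]#[C-]
Why: Base-mediated addition of the phenoxide to acetylene released in the flask (Reppe-type vinylation); the small linear electrophile is indifferent to the two ortho methoxy groups, and alkyl aryl ethers are inert to KOH in DMSO.

Step 4
Reactants: 4 2-(ethenyloxy)-1,3-dimethoxy-5-(propan-2-yloxy)benzene; 5 dimethyl squarate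
Product: 8 racemic 4-{[tert-butyl(dimethyl)silyl]oxy}-4-{1-[2,6-dimethoxy-4-(propan-2-yloxy)phenoxy]ethenyl}-2,3-dimethoxycyclobut-2-en-1-one, via vinyllithium 6 (not isolated), via lithium alkoxide 7 (not isolated)
Conditions: 4 (1.2 equiv), t-BuLi (1.1 equiv), THF, –78 °C, 1 h; 5 (1.0 equiv), THF, –78 °C, 30 min; Et3N (0.3 equiv), TBSOTf (1.3 equiv), –78 to –40 °C; aq. NaHCO3
Reagents that add atoms: tert-butyldimethylsilyl trifluoromethanesulfonate, CC(C)(C)[Si](C)(C)OS(=O)(=O)C(F)(F)F
Why: Oxygen-directed vinylic α-lithiation of the enol ether, 1,2-addition of 6 to one of the two equivalent ketone carbonyls of 5 and O-silylation of the cold tertiary alkoxide 7 are each standard organolithium operations; the isopropyl ether was chosen for ring C because it offers the base no benzylic proton. The new quaternary centre forms as a racemate, which does not matter because step 5 destroys it.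

Step 5
Reactants: 8 racemic 4-{[tert-butyl(dimethyl)silyl]oxy}-4-{1-[2,6-dimethoxy-4-(propan-2-yloxy)phenoxy]ethenyl}-2,3-dimethoxycyclobut-2-en-1-one
Product: 11 4-{[tert-butyl(dimethyl)silyl]oxy}-5-[2,6-dimethoxy-4-(propan-2-yloxy)phenoxy]-2,3-dimethoxyphenol, via dienylketene 9 (not isolated), via cyclohexadienone 10 (not isolated)
Conditions: toluene (dry, degassed, 0.01 M), 110 °C, 2 h, Ar, base-washed glassware
Reagents that add atoms: none
Why: Thermal conrotatory four-electron opening of the cyclobutenone breaks the bond between the carbonyl carbon and the silyloxy-bearing carbon and should give the (Z)-dienylketene 9, the silyloxy donor on the breaking bond turning outward and the 1-aryloxyvinyl group inward, next to the ketene. Disrotatory six-electron electrocyclisation of 9 then joins the ketene carbon to the vinyl CH2 (the C2–C3 bond of ring D) and closes the six-membered carbocycle as dienone 10. Tautomerisation of 10 aromatises ring D, leaving the ketene oxygen as the free C3 hydroxyl and the former carbinol oxygen as the silyl ether at C6. The closest known reaction type is the Moore rearrangement of 4-alkenyl-4-hydroxy- or 4-silyloxycyclobutenones made from squaric esters, which gives oxygenated hydroquinones or their mono-ethers; the aryloxy group on the enol ether oxygen is the only new element. No stereocentre is formed and the racemic centre of 8 is erased. The step needs outward rotation of the oxygen substituent, which the donor character of the silyloxy group secures, and it needs the ketene to cyclise before it is intercepted, which dilution in dry, acid-free toluene should secure. Because the carbinol oxygen is capped, the path to a furanone through an inward hydroxyl is closed and the two para oxygens of ring D come out differentiated.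

Step 6
Reactants: 11 4-{[tert-butyl(dimethyl)silyl]oxy}-5-[2,6-dimethoxy-4-(propan-2-yloxy)phenoxy]-2,3-dimethoxyphenol
Product: 12 tert-butyl{6-[2,6-dimethoxy-4-(propan-2-yloxy)phenoxy]-2,3,4-trimethoxyphenoxy}dimethylsilane
Conditions: MeI (1.5 equiv), K2CO3, acetone, 40 °C
Reagents that add atoms: iodomethane, CI
Why: Williamson methylation of the only free hydroxyl (ring D C3); the aryl silyl ether at C6, flanked on both sides, should be stable to carbonate in dry acetone, so no steric discrimination between two hydroxyls is required.

Step 7
Reactants: 13 3,4,5-trimethoxyphenol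
Product: 14 2-bromo-3,4,5-trimethoxyphenol
Conditions: NBS (1.0 equiv), CH2Cl2, –40 to 0 °C
Reagents that add atoms: N-bromosuccinimide, O=C1CCC(=O)N1Br
Why: Electrophilic aromatic bromination ortho to the hydroxyl; C2 and C6 are equivalent and are the only free positions, and one equivalent of reagent at low temperature should limit dibromination.

Step 8
Reactants: 14 2-bromo-3,4,5-trimethoxyphenol
Product: 17 3,4,5-trimethoxy-2-(trimethylsilyl)phenyl trifluoromethanesulfonate, via aryl silyl ether 15 (not isolated), via lithium silylphenolate 16 (not isolated)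
Conditions: HMDS, THF, 70 °C, then evaporation; n-BuLi, THF, –100 to –80 °C; Tf2O, –100 °C to rt
Reagents that add atoms: hexamethyldisilazane, C[Si](C)(C)N[Si](C)(C)C; trifluoromethanesulfonic anhydride, O=S(=O)(OS(=O)(=O)C(F)(F)F)C(F)(F)F
Why: O-silylation, bromine–lithium exchange and 1,3 oxygen-to-carbon silyl migration (retro-Brook rearrangement) give phenolate 16, which is trapped as the triflate; this is the standard way from ortho-bromophenols to ortho-silylaryl triflates.

Step 9
Reactants: 12 tert-butyl{6-[2,6-dimethoxy-4-(propan-2-yloxy)phenoxy]-2,3,4-trimethoxyphenoxy}dimethylsilane; 17 3,4,5-trimethoxy-2-(trimethylsilyl)phenyl trifluoromethanesulfonate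
Product: 20 1,3-dimethoxy-5-(propan-2-yloxy)-2-[3,4,5-trimethoxy-2-(3,4,5-trimethoxyphenoxy)phenoxy]benzene, via cesium phenolate 18 (not isolated), via 3,4,5-trimethoxybenzyne 19 (not isolated)
Conditions: CsF (5 equiv), 18-crown-6 (1 equiv), MeCN, rt, 1 h; then 17 (1.5 equiv), rt, 12 h
Reagents that add atoms: none
Why: Fluoride first cleaves the aryl silyl ether to phenolate 18 and then triggers 1,2-elimination of 17 to aryne 19; O-arylation of phenoxides by arynes tolerates di-ortho-substituted nucleophiles. The methoxy group next to the triple bond polarises 19 so that the phenoxide adds to the remote carbon, giving the 3,4,5-trimethoxyphenyl ether, and the aryl anion is protonated by the solvent.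

Step 10
Reactants: 20 1,3-dimethoxy-5-(propan-2-yloxy)-2-[3,4,5-trimethoxy-2-(3,4,5-trimethoxyphenoxy)phenoxy]benzene
Product: 21 3,5-dimethoxy-4-[3,4,5-trimethoxy-2-(3,4,5-trimethoxyphenoxy)phenoxy]phenol
Conditions: BCl3 (3 equiv), CH2Cl2, –78 to –30 °C; MeOH, aq. NaHCO3
Reagents that add atoms: none
Why: Lewis-acid dealkylation; the secondary isopropyl group leaves by ionisation at temperatures at which aryl methyl ethers, which need displacement at carbon, are not yet attacked, and diaryl ethers are inert.

Step 11
Reactants: 21 3,5-dimethoxy-4-[3,4,5-trimethoxy-2-(3,4,5-trimethoxyphenoxy)phenoxy]phenol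
Product: 22 3,5-dimethoxy-4-[3,4,5-trimethoxy-2-(3,4,5-trimethoxyphenoxy)phenoxy]phenyl trifluoromethanesulfonate
Conditions: Tf2O, pyridine, CH2Cl2, 0 °C
Reagents that add atoms: trifluoromethanesulfonic anhydride, O=S(=O)(OS(=O)(=O)C(F)(F)F)C(F)(F)F
Why: O-sulfonylation of the only free phenol, which has two ortho hydrogens, gives the cross-coupling electrophile.

Step 12
Reactants: 23 2,4,6-trimethoxyphenol; 24 2-fluoro-4,6-dimethoxybenzaldehyde
Product: 25 2,4-dimethoxy-6-(2,4,6-trimethoxyphenoxy)benzaldehyde
Conditions: K2CO3, DMAc, 130 °C, Ar
Reagents that add atoms: none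
Why: Nucleophilic aromatic substitution of fluoride activated by the ortho formyl group (addition–elimination through a Meisenheimer adduct); the two methoxy groups of 24 are meta to the carbon attacked and do not destabilise the adduct, and fluoride is the only good leaving group.

Step 13
Reactants: 25 2,4-dimethoxy-6-(2,4,6-trimethoxyphenoxy)benzaldehyde
Product: 27 2,4-dimethoxy-6-(2,4,6-trimethoxyphenoxy)phenol, via aryl formate 26 (not isolated)
Conditions: mCPBA, CH2Cl2, 0 °C to rt; then K2CO3 (cat.), MeOH, rt
Reagents that add atoms: 3-chloroperoxybenzoic acid, OOC(=O)c1cccc(Cl)c1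
Why: Baeyer–Villiger (Dakin-type) oxidation; the electron-rich aryl group with ortho and para oxygen donors migrates in preference to hydrogen to give formate 26, and methanolysis releases the phenol.

Step 14
Reactants: 22 3,5-dimethoxy-4-[3,4,5-trimethoxy-2-(3,4,5-trimethoxyphenoxy)phenoxy]phenyl trifluoromethanesulfonate; 27 2,4-dimethoxy-6-(2,4,6-trimethoxyphenoxy)phenol
Product: 28 2-(2-{3,5-dimethoxy-4-[3,4,5-trimethoxy-2-(3,4,5-trimethoxyphenoxy)phenoxy]phenoxy}-3,5-dimethoxyphenoxy)-1,3,5-trimethoxybenzene
Conditions: Pd(OAc)2 (5 mol %), 2-di-tert-butylphosphino-2',4',6'-triisopropylbiphenyl (10 mol %), K3PO4, toluene, 100 °C, slow addition of 22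
Reagents that add atoms: none
Why: Palladium-catalysed C–O cross-coupling of an aryl triflate with a phenol; the triflate carbon has two ortho hydrogens and two meta methoxy groups, so oxidative addition is not retarded, and the bulky electron-rich biarylphosphine promotes reductive elimination of the hindered ether from divalent palladium.

Step 15
Reactants: 28 2-(2-{3,5-dimethoxy-4-[3,4,5-trimethoxy-2-(3,4,5-trimethoxyphenoxy)phenoxy]phenoxy}-3,5-dimethoxyphenoxy)-1,3,5-trimethoxybenzene
Product: 29 2-(2-{4-[3,4,5-trihydroxy-2-(3,4,5-trihydroxyphenoxy)phenoxy]-3,5-dihydroxyphenoxy}-3,5-dihydroxyphenoxy)benzene-1,3,5-triol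
Conditions: BBr3 (30 equiv), CH2Cl2, –78 °C to rt, Ar; MeOH, then degassed H2O
Reagents that add atoms: none
Why: Lewis-acid cleavage of all thirteen aryl methyl ethers through aryloxyborane intermediates; diaryl ether bonds do not react with BBr3, and the work-up is kept acidic and oxygen-free because the product is an easily oxidised polyphenol.

## Compound list

1 | 2,6-dimethoxy-1,4-benzoquinone | COC1=CC(=O)C=C(OC)C1=O | starting material
2 | 2,6-dimethoxybenzene-1,4-diol | COc1cc(O)cc(OC)c1O | intermediate
3 | 2,6-dimethoxy-4-(propan-2-yloxy)phenol | COc1cc(OC(C)C)cc(OC)c1O | intermediate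
4 | 2-(ethenyloxy)-1,3-dimethoxy-5-(propan-2-yloxy)benzene | C=COc1c(OC)cc(OC(C)C)cc1OC | intermediate
5 | dimethyl squarate (3,4-dimethoxycyclobut-3-ene-1,2-dione) | COC1=C(OC)C(=O)C1=O | starting material
6 | {1-[2,6-dimethoxy-4-(propan-2-yloxy)phenoxy]ethenyl}lithium | [Li]C(=C)Oc1c(OC)cc(OC(C)C)cc1OC | intermediate
7 | racemic lithium 1-{1-[2,6-dimethoxy-4-(propan-2-yloxy)phenoxy]ethenyl}-2,3-dimethoxy-4-oxocyclobut-2-en-1-olate | [Li+].COC1=C(OC)C([O-])(C(=C)Oc2c(OC)cc(OC(C)C)cc2OC)C1=O | intermediate
8 | racemic 4-{[tert-butyl(dimethyl)silyl]oxy}-4-{1-[2,6-dimethoxy-4-(propan-2-yloxy)phenoxy]ethenyl}-2,3-dimethoxycyclobut-2-en-1-one | COC1=C(OC)C(O[Si](C)(C)C(C)(C)C)(C(=C)Oc2c(OC)cc(OC(C)C)cc2OC)C1=O | intermediate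
9 | (3Z)-4-{[tert-butyl(dimethyl)silyl]oxy}-5-[2,6-dimethoxy-4-(propan-2-yloxy)phenoxy]-2,3-dimethoxyhexa-1,3,5-trien-1-one | O=C=C(OC)/C(OC)=C(O[Si](C)(C)C(C)(C)C)\C(=C)Oc1c(OC)cc(OC(C)C)cc1OC | intermediate
10 | 4-{[tert-butyl(dimethyl)silyl]oxy}-5-[2,6-dimethoxy-4-(propan-2-yloxy)phenoxy]-2,3-dimethoxycyclohexa-2,4-dien-1-one | COC1=C(OC)C(O[Si](C)(C)C(C)(C)C)=C(Oc2c(OC)cc(OC(C)C)cc2OC)CC1=O | intermediate
11 | 4-{[tert-butyl(dimethyl)silyl]oxy}-5-[2,6-dimethoxy-4-(propan-2-yloxy)phenoxy]-2,3-dimethoxyphenol | COc1c(O)cc(Oc2c(OC)cc(OC(C)C)cc2OC)c(O[Si](C)(C)C(C)(C)C)c1OC | intermediate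
12 | tert-butyl{6-[2,6-dimethoxy-4-(propan-2-yloxy)phenoxy]-2,3,4-trimethoxyphenoxy}dimethylsilane | COc1cc(Oc2c(OC)cc(OC(C)C)cc2OC)c(O[Si](C)(C)C(C)(C)C)c(OC)c1OC | intermediate
13 | 3,4,5-trimethoxyphenol | COc1cc(O)cc(OC)c1OC | starting material
14 | 2-bromo-3,4,5-trimethoxyphenol | COc1cc(O)c(Br)c(OC)c1OC | intermediate
15 | (2-bromo-3,4,5-trimethoxyphenoxy)trimethylsilane | COc1cc(O[Si](C)(C)C)c(Br)c(OC)c1OC | intermediate
16 | lithium 3,4,5-trimethoxy-2-(trimethylsilyl)phenolate | [Li+].COc1cc([O-])c([Si](C)(C)C)c(OC)c1OC | intermediate
17 | 3,4,5-trimethoxy-2-(trimethylsilyl)phenyl trifluoromethanesulfonate | COc1cc(OS(=O)(=O)C(F)(F)F)c([Si](C)(C)C)c(OC)c1OC | intermediate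
18 | cesium 6-[2,6-dimethoxy-4-(propan-2-yloxy)phenoxy]-2,3,4-trimethoxyphenolate | [Cs+].COc1cc(Oc2c(OC)cc(OC(C)C)cc2OC)c([O-])c(OC)c1OC | intermediate
19 | 3,4,5-trimethoxybenzyne (1,2-didehydro-3,4,5-trimethoxybenzene) | COC1=CC#CC(OC)=C1OC | intermediate
20 | 1,3-dimethoxy-5-(propan-2-yloxy)-2-[3,4,5-trimethoxy-2-(3,4,5-trimethoxyphenoxy)phenoxy]benzene | COc1cc(Oc2c(OC)cc(OC(C)C)cc2OC)c(Oc2cc(OC)c(OC)c(OC)c2)c(OC)c1OC | intermediate
21 | 3,5-dimethoxy-4-[3,4,5-trimethoxy-2-(3,4,5-trimethoxyphenoxy)phenoxy]phenol | COc1cc(Oc2c(OC)cc(O)cc2OC)c(Oc2cc(OC)c(OC)c(OC)c2)c(OC)c1OC | intermediate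
22 | 3,5-dimethoxy-4-[3,4,5-trimethoxy-2-(3,4,5-trimethoxyphenoxy)phenoxy]phenyl trifluoromethanesulfonate | COc1cc(Oc2c(OC)cc(OS(=O)(=O)C(F)(F)F)cc2OC)c(Oc2cc(OC)c(OC)c(OC)c2)c(OC)c1OC | intermediate
23 | 2,4,6-trimethoxyphenol | COc1cc(OC)c(O)c(OC)c1 | starting material
24 | 2-fluoro-4,6-dimethoxybenzaldehyde | COc1cc(F)c(C=O)c(OC)c1 | starting material
25 | 2,4-dimethoxy-6-(2,4,6-trimethoxyphenoxy)benzaldehyde | COc1cc(OC)c(C=O)c(Oc2c(OC)cc(OC)cc2OC)c1 | intermediate
26 | 2,4-dimethoxy-6-(2,4,6-trimethoxyphenoxy)phenyl formate | COc1cc(OC)c(OC=O)c(Oc2c(OC)cc(OC)cc2OC)c1 | intermediate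
27 | 2,4-dimethoxy-6-(2,4,6-trimethoxyphenoxy)phenol | COc1cc(OC)c(O)c(Oc2c(OC)cc(OC)cc2OC)c1 | intermediate
28 | 2-(2-{3,5-dimethoxy-4-[3,4,5-trimethoxy-2-(3,4,5-trimethoxyphenoxy)phenoxy]phenoxy}-3,5-dimethoxyphenoxy)-1,3,5-trimethoxybenzene | COc1cc(OC)c(Oc2cc(OC)cc(OC)c2Oc2cc(OC)c(Oc3cc(OC)c(OC)c(OC)c3Oc3cc(OC)c(OC)c(OC)c3)c(OC)c2)c(OC)c1 | intermediate
29 | 2-(2-{4-[3,4,5-trihydroxy-2-(3,4,5-trihydroxyphenoxy)phenoxy]-3,5-dihydroxyphenoxy}-3,5-dihydroxyphenoxy)benzene-1,3,5-triol | Oc1cc(O)c(Oc2cc(O)cc(O)c2Oc2cc(O)c(Oc3cc(O)c(O)c(O)c3Oc3cc(O)c(O)c(O)c3)c(O)c2)c(O)c1 | target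

## Step count and least certain steps

Total step count: 15. Longest linear sequence: 11 steps (steps 1 to 6, 9, 10, 11, 14 and 15); steps 7 and 8 (aryne precursor) and steps 12 and 13 (A–B phenol) are side branches.

Step 5 (key step). The most likely failure is interception of ketene 9 before it cyclises. The 2,6-disubstituted aryloxy group on the vinyl unit crowds the geometry needed for six-electron closure, so dimerisation, capture by traces of water or acid-promoted loss of the enol ether could compete. The fallback gives up the ring expansion and makes the C–O–D ether by copper-mediated coupling. It sets out from 3 and 17 and comes back at 20. Purchased 2,3,4-trimethoxyphenol F1 would be brominated ortho to the hydroxyl (NBS, CH2Cl2, low temperature) to 6-bromo-2,3,4-trimethoxyphenol F2. O-arylation of F2 with the aryne from 17 (CsF, MeCN, rt) should give 1-bromo-3,4,5-trimethoxy-2-(3,4,5-trimethoxyphenoxy)benzene F3. Ullmann coupling of F3 with phenol 3 (copper monoiodide CuI, picolinic acid, K3PO4, DMSO, 100 °C) would give 20. This joins two hindered, electron-rich partners, which is the reason it is kept as the reserve and not the plan.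

Step 4. The most likely failure is proton abstraction from ring C of 4, at the C–H between the methoxy and isopropoxy groups, competing with the vinylic α-metalation; both sites are activated by oxygen and the ring site by two donors. The fallback makes the same vinyllithium by bromine–lithium exchange, which outruns any proton transfer. It sets out from 3 and comes back at 8. Phenol 3 with trichloroethylene (K2CO3, DMF, 70 °C) should give 2-{[(E)-1,2-dichloroethenyl]oxy}-1,3-dimethoxy-5-(propan-2-yloxy)benzene F4. n-BuLi (2.2 equiv, THF, –78 to –40 °C) followed by water would give 2-(ethynyloxy)-1,3-dimethoxy-5-(propan-2-yloxy)benzene F5. Markovnikov addition of HBr (1 equiv, pentane, –78 °C) would give 2-[(1-bromoethenyl)oxy]-1,3-dimethoxy-5-(propan-2-yloxy)benzene F6. Exchange with t-BuLi (2 equiv, –100 °C) gives 6, which is carried on with 5 and the silyl triflate as in step 4 to 8. The intermediates are more sensitive than 4, which is why this stands in reserve.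

Step 14. The most likely failure is attack of the potassium phenolate of 27 on the sulfur of triflate 22, returning 21, because the hindered nucleophile slows the productive steps at palladium. The fallback brings ring C in as an aryne, as ring E was brought in. It sets out from 21 and comes back at 28, at the cost of one extra step. Bromination of 21 ortho to the hydroxyl (NBS, CH2Cl2, –40 °C) should give 2-bromo-3,5-dimethoxy-4-[3,4,5-trimethoxy-2-(3,4,5-trimethoxyphenoxy)phenoxy]phenol F7. The sequence of step 8 (HMDS; n-BuLi; Tf2O) would give 3,5-dimethoxy-4-[3,4,5-trimethoxy-2-(3,4,5-trimethoxyphenoxy)phenoxy]-2-(trimethylsilyl)phenyl trifluoromethanesulfonate F8. CsF in MeCN with phenol 27 would then give 28, the methoxy group next to the triple bond again directing the phenoxide to the remote carbon.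

Step 15. The most likely failure is incomplete cleavage of the thirteen methyl ethers, since boron chelates of the vicinal oxygen arrays slow the last cleavages, together with air oxidation of the pyrogallol-type rings during isolation. The fallback separates demethylation from isolation of the free polyphenol. It sets out from 28 and comes back at 29. The crude demethylation product would be acetylated (Ac2O, pyridine) to the tridecaacetate of 29 F9, which is stable to air and can be purified on silica away from under-demethylated material. Acid-catalysed methanolysis (HCl in MeOH, rt, Ar) would then release 29.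

Step 12. The most likely failure is slow substitution, because the ortho and para methoxy groups weaken the activating power of the formyl group and the nucleophile is di-ortho-substituted, with degradation of the aldehyde at the temperature then needed. The fallback replaces substitution by copper catalysis. It sets out from 23 and comes back at 25. Ullmann coupling of 23 with 2-bromo-4,6-dimethoxybenzaldehyde F10 (copper monoiodide CuI, N,N-dimethylglycine, Cs2CO3, dioxane, 100 °C) would give 25, the ortho formyl group assisting the copper step.

## Further compounds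

F1 | step 5 | 2,3,4-trimethoxyphenol | COc1ccc(O)c(OC)c1OC
F2 | step 5 | 6-bromo-2,3,4-trimethoxyphenol | COc1cc(Br)c(O)c(OC)c1OC
F3 | step 5 | 1-bromo-3,4,5-trimethoxy-2-(3,4,5-trimethoxyphenoxy)benzene | COc1cc(Br)c(Oc2cc(OC)c(OC)c(OC)c2)c(OC)c1OC
F4 | step 4 | 2-{[(E)-1,2-dichloroethenyl]oxy}-1,3-dimethoxy-5-(propan-2-yloxy)benzene | Cl/C=C(/Cl)Oc1c(OC)cc(OC(C)C)cc1OC
F5 | step 4 | 2-(ethynyloxy)-1,3-dimethoxy-5-(propan-2-yloxy)benzene | C#COc1c(OC)cc(OC(C)C)cc1OC
F6 | step 4 | 2-[(1-bromoethenyl)oxy]-1,3-dimethoxy-5-(propan-2-yloxy)benzene | C=C(Br)Oc1c(OC)cc(OC(C)C)cc1OC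
F7 | step 14 | 2-bromo-3,5-dimethoxy-4-[3,4,5-trimethoxy-2-(3,4,5-trimethoxyphenoxy)phenoxy]phenol | COc1cc(O)c(Br)c(OC)c1Oc1cc(OC)c(OC)c(OC)c1Oc1cc(OC)c(OC)c(OC)c1
F8 | step 14 | 3,5-dimethoxy-4-[3,4,5-trimethoxy-2-(3,4,5-trimethoxyphenoxy)phenoxy]-2-(trimethylsilyl)phenyl trifluoromethanesulfonate | COc1cc(OS(=O)(=O)C(F)(F)F)c([Si](C)(C)C)c(OC)c1Oc1cc(OC)c(OC)c(OC)c1Oc1cc(OC)c(OC)c(OC)c1
F9 | step 15 | tridecaacetate of 29 (all thirteen hydroxyls as acetates) | CC(=O)Oc1cc(OC(C)=O)c(Oc2cc(OC(C)=O)cc(OC(C)=O)c2Oc2cc(OC(C)=O)c(Oc3cc(OC(C)=O)c(OC(C)=O)c(OC(C)=O)c3Oc3cc(OC(C)=O)c(OC(C)=O)c(OC(C)=O)c3)c(OC(C)=O)c2)c(OC(C)=O)c1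
F10 | step 12 | 2-bromo-4,6-dimethoxybenzaldehyde | COc1cc(Br)c(C=O)c(OC)c1
A1 | alternative 1 | 1,3-dimethoxy-5-[2-(2,6-dimethoxyphenoxy)-6-methoxyphenoxy]-2-[3,4,5-trimethoxy-2-(3,4,5-trimethoxyphenoxy)phenoxy]benzene | COc1cccc(OC)c1Oc1cccc(OC)c1Oc1cc(OC)c(Oc2cc(OC)c(OC)c(OC)c2Oc2cc(OC)c(OC)c(OC)c2)c(OC)c1
A2 | alternative 1 | 4-(2-{3,5-dimethoxy-4-[3,4,5-trimethoxy-2-(3,4,5-trimethoxyphenoxy)phenoxy]phenoxy}-5-hydroxy-3-methoxyphenoxy)-3,5-dimethoxyphenol | COc1cc(O)cc(OC)c1Oc1cc(O)cc(OC)c1Oc1cc(OC)c(Oc2cc(OC)c(OC)c(OC)c2Oc2cc(OC)c(OC)c(OC)c2)c(OC)c1
A3 | alternative 2 | diethyl 2-[2-(benzyloxy)-3,5-dimethoxyphenoxy]propanedioate | CCOC(=O)C(Oc1cc(OC)cc(OC)c1OCc1ccccc1)C(=O)OCC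
A4 | alternative 2 | diethyl 3-oxopentanedioate | CCOC(=O)CC(=O)CC(=O)OCC
A5 | alternative 2 | diethyl 5-[2-(benzyloxy)-3,5-dimethoxyphenoxy]-2,4,6-trihydroxybenzene-1,3-dicarboxylate | CCOC(=O)c1c(O)c(Oc2cc(OC)cc(OC)c2OCc2ccccc2)c(O)c(C(=O)OCC)c1O
A6 | alternative 3 | 4-hydroxy-6-methyl-3-[3,4,5-trimethoxy-2-(3,4,5-trimethoxyphenoxy)phenoxy]-2H-pyran-2-one | CC1=CC(O)=C(Oc2cc(OC)c(OC)c(OC)c2Oc2cc(OC)c(OC)c(OC)c2)C(=O)O1
A7 | alternative 3 | methyl 3,5-dioxo-2-[3,4,5-trimethoxy-2-(3,4,5-trimethoxyphenoxy)phenoxy]hexanoate | COC(=O)C(Oc1cc(OC)c(OC)c(OC)c1Oc1cc(OC)c(OC)c(OC)c1)C(=O)CC(C)=O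
A8 | alternative 3 | 2-[3,4,5-trimethoxy-2-(3,4,5-trimethoxyphenoxy)phenoxy]benzene-1,3,5-triol | Oc1cc(O)c(Oc2cc(OC)c(OC)c(OC)c2Oc2cc(OC)c(OC)c(OC)c2)c(O)c1
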